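**Strategy.** Everything rests on the C2–C1′ bond. Ring C is not closed from a chalcone: the whole A/C bicycle is first made as a flat, achiral chromone that already carries the C8 prenyl group. Ring B is then delivered to C2, the β-carbon of the O1–C2=C3–C4=O vinylogous ester of ring C, by a rhodium-catalysed enantioselective conjugate arylation. This one operation joins the two halves and sets C2; C2 then steers the oxygenation of C3 to the trans face. The precursor, 5-hydroxy-7-methoxy-8-prenylchromone, owes its C8 substituent to an O5→C6→C8 Claisen–Cope relay.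

Key step: step 4

Remarks on the chemistry (assumptions):
- The (S)-configured atropisomeric bisphosphine is taken to give the (2S)-flavanone, by the quadrant model that holds for Rh/biaryl-bisphosphine additions to cyclic enones. If the sense proves opposite, the (R)-ligand is used and nothing else changes.
- (2S) in 11 and 12 and (2R) in 13 and 14 denote the same spatial arrangement at C2; the descriptor changes because O3 raises the CIP rank of C3.

**Step 1**
Reactants: 1 2′,6′-dihydroxy-4′-methoxyacetophenone; 2 N,N-dimethylformamide dimethyl acetal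
Product: 4 5-hydroxy-7-methoxy-4H-chromen-4-one, via enaminone 3 (not isolated)
Conditions: 2 (1.3 equiv), toluene, 80 °C; then conc. HCl, CH2Cl2, 40 °C
Reagents that add atoms: N,N-dimethylformamide dimethyl acetal (2), COC(OC)N(C)C
Why: Enaminone route to chromones: the amide acetal condenses with the acetyl CH3 to enaminone 3, and under acid either of the two equivalent ortho hydroxyls adds to the β-carbon with loss of dimethylamine (addition–elimination), so only one chromone can form and no stereocentre arises.

**Step 2**
Reactants: 4 5-hydroxy-7-methoxy-4H-chromen-4-one; 5 prenyl bromide (1-bromo-3-methylbut-2-ene)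
Product: 6 7-methoxy-5-(3-methylbut-2-enyloxy)-4H-chromen-4-one
Conditions: 5 (1.5 equiv), K2CO3, DMF, 50 °C
Reagents that add atoms: prenyl bromide (5), CC(C)=CCBr
Why: Williamson O-alkylation of the only phenol with a primary allylic bromide under carbonate conditions in a dipolar aprotic solvent, which favours O- over C-alkylation; no stereocentre.

**Step 3**
Reactants: 6 7-methoxy-5-(3-methylbut-2-enyloxy)-4H-chromen-4-one
Product: 9 5-hydroxy-7-methoxy-8-(3-methylbut-2-enyl)-4H-chromen-4-one, via C6 dimethylallyl dienone 7 (not isolated), via C8 prenyl dienone 8 (not isolated)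
Conditions: Eu(fod)3 (10 mol %), NaHCO3, PhCl, 85 °C
Reagents that add atoms: none
Why: Lewis-acid-accelerated aromatic Claisen–Cope (para-Claisen) cascade: Eu(III) chelated between the C4 carbonyl and O5 should trigger the [3,3] shift to C6 (dienone 7), a second [3,3] shift through C7=C8 should carry the allyl unit to C8 with the linear prenyl terminus restored (dienone 8), and enolisation to the hydrogen-bonded 5-phenol drives the sequence; no stereocentre survives.

**Step 4**
Reactants: 9 5-hydroxy-7-methoxy-8-(3-methylbut-2-enyl)-4H-chromen-4-one; 10 3-hydroxy-4-methoxyphenylboronic acid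
Product: 11 (2S)-5-hydroxy-2-(3-hydroxy-4-methoxyphenyl)-7-methoxy-8-(3-methylbut-2-enyl)chroman-4-one
Conditions: [RhOH(cod)]2 (2 mol %), (S)-MeO-F12-BIPHEP (4.4 mol %), 10 (2.5 equiv), CH2Cl2/H2O, 20 °C
Reagents that add atoms: 3-hydroxy-4-methoxyphenylboronic acid (10), COc1ccc(B(O)O)cc1O
Why: Boron-to-rhodium transmetalation gives an aryl–Rh(I) bisphosphine species, the chromone C2=C3 bond inserts into it (syn carborhodation, aryl to C2, Rh to C3), and the oxa-π-allyl rhodium enolate is protonated by water faster than β-oxygen elimination can open the pyranone, which regenerates Rh–OH. The closest known reaction type is the Hayashi–Miyaura asymmetric 1,4-addition of arylboronic acids to chromones to give 2-arylchroman-4-ones. No ring is closed: the C2–C1′ bond is formed on the preformed pyranone, so no mode of cyclisation is at issue. The new C2 stereocentre is set by the catalyst alone, the C2-symmetric atropisomeric ligand leaving one enantioface of C2 open in the insertion step, and the (2S) sense is the one that becomes (2R) of the target once O3 is in place. The step needs 1,4- over 1,2-addition, a single arylation and an untouched prenyl group: the electron-poor phosphine speeds insertion into the vinylogous ester, the peri 5-OH hydrogen bond to C4=O raises the electrophilicity of C2 and keeps that phenol off the metal, the product ketone is shielded by two ortho substituents, and an unactivated trisubstituted alkene does not insert into Ar–Rh. Base-free conditions at 20 °C should avoid retro-oxa-Michael racemisation of the product.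

**Step 5**
Reactants: 11 (2S)-5-hydroxy-2-(3-hydroxy-4-methoxyphenyl)-7-methoxy-8-(3-methylbut-2-enyl)chroman-4-one
Product: 12 (2S)-7-methoxy-2-[4-methoxy-3-(trimethylsilyloxy)phenyl]-8-(3-methylbut-2-enyl)-4,5-bis(trimethylsilyloxy)-2H-chromene
Conditions: TMSOTf (3.5 equiv), Et3N (5 equiv), CH2Cl2, 0 °C; pentane, filtration, used crude
Reagents that add atoms: trimethylsilyl trifluoromethanesulfonate, C[Si](C)(C)OS(=O)(=O)C(F)(F)F
Why: Soft enolisation: O-silylation of both phenols and of the C4 carbonyl followed by loss of a C3 proton to the amine gives the only possible enol silane without a free enolate, so retro-oxa-Michael opening and loss of the C2 configuration are avoided; C2 is untouched.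

**Step 6**
Reactants: 12 (2S)-7-methoxy-2-[4-methoxy-3-(trimethylsilyloxy)phenyl]-8-(3-methylbut-2-enyl)-4,5-bis(trimethylsilyloxy)-2H-chromene
Product: 14 (2R,3R)-3,5-dihydroxy-2-(3-hydroxy-4-methoxyphenyl)-7-methoxy-8-(3-methylbut-2-enyl)chroman-4-one (CNP0302743.1), via silyloxy epoxide 13 (not isolated)
Conditions: DMDO (1.05 equiv, acetone), CH2Cl2, −78 °C; then 1 M HCl, THF, 0 °C
Reagents that add atoms: dimethyldioxirane, CC1(C)OO1
Why: Rubottom oxidation: the electron-rich enol silane should be epoxidised by one equivalent of the neutral dioxirane at −78 °C well before the trisubstituted prenyl alkene, oxygen is delivered to C3 on the face anti to the adjacent C2 aryl group, and acid hydrolysis opens silyloxy epoxide 13 to the 3-hydroxy-4-ketone and frees both phenols, giving the 2,3-trans (2R,3R) isomer, which is also the thermodynamically preferred C3 epimer.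

**Compound list**

1 | 2′,6′-dihydroxy-4′-methoxyacetophenone | CC(=O)c1c(O)cc(OC)cc1O | starting material
2 | N,N-dimethylformamide dimethyl acetal | COC(OC)N(C)C | starting material
3 | (E)-1-(2,6-dihydroxy-4-methoxyphenyl)-3-(dimethylamino)prop-2-en-1-one | CN(C)/C=C/C(=O)c1c(O)cc(OC)cc1O | intermediate
4 | 5-hydroxy-7-methoxy-4H-chromen-4-one | O=c1ccoc2cc(OC)cc(O)c12 | intermediate
5 | prenyl bromide (1-bromo-3-methylbut-2-ene) | CC(C)=CCBr | starting material
6 | 7-methoxy-5-(3-methylbut-2-enyloxy)-4H-chromen-4-one | O=c1ccoc2cc(OC)cc(OCC=C(C)C)c12 | intermediate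
7 | 7-methoxy-6-(2-methylbut-3-en-2-yl)-6H-chromene-4,5-dione (ortho-Claisen dienone, racemic at C6) | O=C1C=COC2=C1C(=O)C(C(C)(C)C=C)C(OC)=C2 | intermediate
8 | 7-methoxy-8-(3-methylbut-2-enyl)-8H-chromene-4,5-dione (Cope dienone, racemic at C8) | O=C1C=COC2=C1C(=O)C=C(OC)C2CC=C(C)C | intermediate
9 | 5-hydroxy-7-methoxy-8-(3-methylbut-2-enyl)-4H-chromen-4-one | O=c1ccoc2c(CC=C(C)C)c(OC)cc(O)c12 | intermediate
10 | 3-hydroxy-4-methoxyphenylboronic acid | COc1ccc(B(O)O)cc1O | starting material
11 | (2S)-5-hydroxy-2-(3-hydroxy-4-methoxyphenyl)-7-methoxy-8-(3-methylbut-2-enyl)chroman-4-one | COc1ccc([C@H]2Oc3c(CC=C(C)C)c(OC)cc(O)c3C(=O)C2)cc1O | intermediate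
12 | (2S)-7-methoxy-2-[4-methoxy-3-(trimethylsilyloxy)phenyl]-8-(3-methylbut-2-enyl)-4,5-bis(trimethylsilyloxy)-2H-chromene | COc1ccc([C@H]2Oc3c(CC=C(C)C)c(OC)cc(O[Si](C)(C)C)c3C(O[Si](C)(C)C)=C2)cc1O[Si](C)(C)C | intermediate
13 | 3,4-epoxide of 12, oxirane oxygen on the ring face anti to the C2 aryl group, C2 and C3 configured as in the target, 4-OSiMe3 retained | COc1ccc([C@H]2Oc3c(CC=C(C)C)c(OC)cc(O[Si](C)(C)C)c3[C@@]4(O[Si](C)(C)C)[C@@H]2O4)cc1O[Si](C)(C)C | intermediate
14 | (2R,3R)-3,5-dihydroxy-2-(3-hydroxy-4-methoxyphenyl)-7-methoxy-8-(3-methylbut-2-enyl)chroman-4-one (CNP0302743.1) | COc1ccc([C@H]2Oc3c(CC=C(C)C)c(OC)cc(O)c3C(=O)[C@@H]2O)cc1O | target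

**Step count and risks**

Total steps: 6. Longest linear sequence: 6 steps (1 → 4 → 6 → 9 → 11 → 12 → 14).

Steps most likely to fail:

1. Step 4 (key step). Insertion of the electron-rich, C8-substituted pyranone into the aryl–rhodium bond may be slow. The chelated 5-OH may then divert the aryl–rhodium species to protonolysis, so that conversion or face selectivity at C2 falls short. Fallback, which reverses the order of arylation and prenyl transfer: it sets out from 6, which has no free hydroxyl on the chromone and no C8 substituent. The same rhodium-catalysed arylation with 10 should give (2S)-2-(3-hydroxy-4-methoxyphenyl)-7-methoxy-5-(3-methylbut-2-enyloxy)chroman-4-one F1. The Eu(fod)3-catalysed Claisen–Cope shift (CHCl3, 60 °C) is then run on this flavanone, the substrate class on which it is best established, and comes back to the route at 11.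

2. Step 6. The dioxirane may epoxidise the prenyl double bond in competition with the enol silane, or oxygen may be delivered in part syn to the C2 aryl group. Fallback, which replaces electrophilic epoxidation of an enol silane by oxygen transfer to an enolate from a reagent that does not epoxidise isolated alkenes: it sets out from 11. Silylation of both phenols (TBSOTf, 2,6-lutidine, CH2Cl2) should give (2S)-5-(tert-butyldimethylsilyloxy)-2-[3-(tert-butyldimethylsilyloxy)-4-methoxyphenyl]-7-methoxy-8-(3-methylbut-2-enyl)chroman-4-one F2. The potassium enolate (KHMDS, THF, −78 °C) is hydroxylated with 2-(phenylsulfonyl)-3-phenyloxaziridine anti to the C2 aryl group to give the (2R,3R)-3-hydroxy bis-silyl ether F3. Desilylation with HF·pyridine in THF at 0 °C comes back to the route at 14.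

3. Step 3. The cascade may stop at the ortho stage, dienone 7 enolising to the 6-(1,1-dimethylallyl) phenol before the Cope shift, or the allyl group may ionise and return in a [1,3] sense to C6. Fallback, which replaces the sigmatropic relay by a cross-coupling at C8: it sets out from 4. Protection (MOMCl, NaH, DMF) should give 7-methoxy-5-(methoxymethoxy)-4H-chromen-4-one F4. Iodination at the position para to the C5 oxygen (I2, CF3CO2Ag, CH2Cl2, 0 °C) should give 8-iodo-7-methoxy-5-(methoxymethoxy)-4H-chromen-4-one F5. Stille coupling with tributyl(3-methylbut-2-enyl)stannane (Pd(PPh3)4, DMF, 90 °C) should give 7-methoxy-5-(methoxymethoxy)-8-(3-methylbut-2-enyl)-4H-chromen-4-one F6. Acetal cleavage (HCl, MeOH, 40 °C) comes back to the route at 9.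

**Further compounds**

F1 | step 4 | (2S)-2-(3-hydroxy-4-methoxyphenyl)-7-methoxy-5-(3-methylbut-2-enyloxy)chroman-4-one | COc1ccc([C@H]2Oc3cc(OC)cc(OCC=C(C)C)c3C(=O)C2)cc1O
F2 | step 6 | (2S)-5-(tert-butyldimethylsilyloxy)-2-[3-(tert-butyldimethylsilyloxy)-4-methoxyphenyl]-7-methoxy-8-(3-methylbut-2-enyl)chroman-4-one | COc1ccc([C@H]2Oc3c(CC=C(C)C)c(OC)cc(O[Si](C)(C)C(C)(C)C)c3C(=O)C2)cc1O[Si](C)(C)C(C)(C)C
F3 | step 6 | (2R,3R)-5-(tert-butyldimethylsilyloxy)-2-[3-(tert-butyldimethylsilyloxy)-4-methoxyphenyl]-3-hydroxy-7-methoxy-8-(3-methylbut-2-enyl)chroman-4-one | COc1ccc([C@H]2Oc3c(CC=C(C)C)c(OC)cc(O[Si](C)(C)C(C)(C)C)c3C(=O)[C@@H]2O)cc1O[Si](C)(C)C(C)(C)C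
F4 | step 3 | 7-methoxy-5-(methoxymethoxy)-4H-chromen-4-one | O=c1ccoc2cc(OC)cc(OCOC)c12
F5 | step 3 | 8-iodo-7-methoxy-5-(methoxymethoxy)-4H-chromen-4-one | O=c1ccoc2c(I)c(OC)cc(OCOC)c12
F6 | step 3 | 7-methoxy-5-(methoxymethoxy)-8-(3-methylbut-2-enyl)-4H-chromen-4-one | O=c1ccoc2c(CC=C(C)C)c(OC)cc(OCOC)c12
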